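**Retrosynthetic overview**
1. Target 7 ⇐ bis(methyl ether) 4: the two O–Me bonds are cleaved and the four C–Br bonds ortho to the outer OH groups are made last, in one pot.
2. 4 ⇐ quinone 3 (reduction) ⇐ two aryl C–O bonds: bromanil 1 + 2 × 2-bromo-4-methoxyphenol 2 by double addition–elimination, 2,5-selective.
3. The Br ortho to each ether oxygen arrives with 2; the centre-ring Br atoms and all six oxygens arrive with 1 and 2.
4. No ring is built: all three six-membered rings come from 1 and 2, and the centre ring only changes oxidation level (quinone → hydroquinone).

Assumption: the target has no stereocentre and is achiral, so "single enantiomer" needs no stereocontrol; only regiochemistry has to be set.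

**Step 1**
Reactants: 1 tetrabromo-1,4-benzoquinone (bromanil); 2 2-bromo-4-methoxyphenol (2.05 equiv)
Product: 4 2,5-dibromo-3,6-bis(2-bromo-4-methoxyphenoxy)benzene-1,4-diol, via diaryloxyquinone 3 (not isolated)
Conditions: K2CO3 (2.2 equiv), MeCN–THF, 0 °C → rt (2 and base premixed, 1 added last); then aq Na2S2O4, EtOAc, rt
Reagents that add atoms: none
Why: Double addition–elimination (vinylogous SNAr) of the aryloxide on the tetrahaloquinone; the first aryloxy group turns the carbonyl it conjugates with into a vinylogous ester, so the second aryloxide adds conjugate to the other carbonyl and lands para to the first (2,5-pattern), and the dithionite work-up reduces the quinone so that the two new C–O bonds become ordinary diaryl ethers that tolerate BBr3.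

**Step 2**
Reactants: 4 2,5-dibromo-3,6-bis(2-bromo-4-methoxyphenoxy)benzene-1,4-diol
Product: 7 2,5-dibromo-3,6-bis(2,3,5-tribromo-4-hydroxyphenoxy)benzene-1,4-diol (target), via hexol 5 (not isolated), via octabromoquinone 6 (not isolated)
Conditions: BBr3 (3.5 equiv), CH2Cl2, −78 °C → rt; then DMSO (6 equiv), H2O (10 equiv), −20 → 40 °C; then aq Na2S2O4, EtOAc, rt
Reagents that add atoms: boron tribromide, BrB(Br)Br
Why: Proposed new method: a one-pot demethylative oxidative bromination in which BBr3 is both the ether-cleaving reagent and the only bromine source; BBr3 cleaves the two ArO–Me bonds (ArOMe + BBr3 → ArOBBr2 + MeBr), the measured water then turns all B–Br and B–OAr bonds into B(OH)3, free phenol 5 and HBr, and DMSO oxidises that HBr to bromodimethylsulfonium bromide, which substitutes both positions ortho to each outer OH (the strongest donor; its para position is blocked by the ether oxygen and the position ortho to the ether oxygen is only weakly activated), while the same oxidant takes the centre hydroquinone to quinone 6, which the dithionite work-up returns to the hydroquinone; the closest known reaction types are BBr3 cleavage of aryl methyl ethers and HBr/DMSO (bromosulfonium) oxidative bromination of phenols, and their merger with boron-derived bromide as the halogen source is untested.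

**Compound list**
1 | tetrabromo-1,4-benzoquinone (bromanil; 2,3,5,6-tetrabromocyclohexa-2,5-diene-1,4-dione), achiral | O=C1C(Br)=C(Br)C(=O)C(Br)=C1Br | starting material
2 | 2-bromo-4-methoxyphenol, achiral | COc1ccc(O)c(Br)c1 | starting material
3 | 2,5-dibromo-3,6-bis(2-bromo-4-methoxyphenoxy)cyclohexa-2,5-diene-1,4-dione, achiral | O=C1C(Br)=C(Oc2ccc(OC)cc2Br)C(=O)C(Br)=C1Oc1ccc(OC)cc1Br | intermediate (not isolated)
4 | 2,5-dibromo-3,6-bis(2-bromo-4-methoxyphenoxy)benzene-1,4-diol, achiral | COc1ccc(Oc2c(O)c(Br)c(Oc3ccc(OC)cc3Br)c(O)c2Br)c(Br)c1 | intermediate
5 | 2,5-dibromo-3,6-bis(2-bromo-4-hydroxyphenoxy)benzene-1,4-diol (hexol), achiral | Oc1ccc(Oc2c(O)c(Br)c(Oc3ccc(O)cc3Br)c(O)c2Br)c(Br)c1 | intermediate (not isolated)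
6 | 2,5-dibromo-3,6-bis(2,3,5-tribromo-4-hydroxyphenoxy)cyclohexa-2,5-diene-1,4-dione, achiral | O=C1C(Br)=C(Oc2cc(Br)c(O)c(Br)c2Br)C(=O)C(Br)=C1Oc1cc(Br)c(O)c(Br)c1Br | intermediate (not isolated)
7 | 2,5-dibromo-3,6-bis(2,3,5-tribromo-4-hydroxyphenoxy)benzene-1,4-diol, achiral | Oc1c(Br)cc(Oc2c(O)c(Br)c(Oc3cc(Br)c(O)c(Br)c3Br)c(O)c2Br)c(Br)c1Br | target

**Totals**
Total step count: 2. Longest linear sequence: 2.

**Steps most likely to fail**
The route has only two steps, so both are ranked here and there is no third.

First, step 2 (the proposed new step). Three things can go wrong: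
- the bromosulfonium reagent made from boron-derived HBr may stop after one bromination per outer ring;
- the centre ring rests as quinone 6 in HBr, where bromide could displace an aryloxy group or ipso attack could cut the ether;
- activated DMSO could methylthiomethylate the phenols.

The fallback uses only known chemistry and sets out from 4. BBr3 in CH2Cl2 with an ordinary aqueous work-up gives the hexol 5 as an isolated compound. Molecular bromine (5.1 equiv) with NaOAc in AcOH–CH2Cl2 at 0 °C → rt then brominates the four positions ortho to the outer OH groups and oxidises the centre ring. This arrives at quinone 6, where the fallback comes back to the route, and aqueous Na2S2O4 gives 7. This fallback makes no compound outside the compound list (F0).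

Second, step 1. The electron-rich aryloxide can transfer an electron to bromanil instead of adding. A third or fourth aryloxide can displace the remaining Br. Traces of water give bromanilic acid, and some 2,6-isomer may form.

The fallback moves the C–O bond formation away from the quinone and sets out from 2. A copper-catalysed Ullmann coupling of 2 with commercial 1,4-diiodo-2,5-dimethoxybenzene (COc1cc(I)c(OC)cc1I; CuI, picolinic acid, K3PO4, DMSO, 90 °C, the aryl iodide reacting ahead of the aryl bromide) gives 1,4-dimethoxy-2,5-bis(2-bromo-4-methoxyphenoxy)benzene F1. BBr3 in CH2Cl2 cleaves all four methyl ethers to 2,5-bis(2-bromo-4-hydroxyphenoxy)benzene-1,4-diol F2. Bromine (7.2 equiv) in AcOH then brominates the two free centre positions and the four outer positions ortho to OH and oxidises the centre ring. This arrives at quinone 6, where the fallback comes back to the route, and aqueous Na2S2O4 gives 7.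

**Further compounds**
F0 | step 2 | none | none
F1 | step 1 | 1,4-dimethoxy-2,5-bis(2-bromo-4-methoxyphenoxy)benzene | COc1cc(Oc2ccc(OC)cc2Br)c(OC)cc1Oc1ccc(OC)cc1Br
F2 | step 1 | 2,5-bis(2-bromo-4-hydroxyphenoxy)benzene-1,4-diol | Oc1ccc(Oc2cc(O)c(Oc3ccc(O)cc3Br)cc2O)c(Br)c1
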